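Substrate and product together hold the charge in the midnight run, 99.8% of it at 120 h, so we can count what each flask has made by its product fraction and ask how much of that each free enzyme charged has given.

| setting | midnight | autumn | winter | Monday's | Wednesday's |
|---|---|---|---|---|---|
| substrate | 0.10 M | 0.10 M | 0.20 M | 0.10 M | 0.10 M |
| free enzyme | 0.0067 mol% | 0.015 mol% | 0.01 mol% | 0.01 mol% | 0.01 mol% |
| temperature | 10 °C | 32 °C | 10 °C |  |  |
| remark | run made earlier | run made earlier | run made earlier | at 0 °C throughout | at 40 °C until 6.0 h, from then on at 0 °C |
| time |  |  |  | 20 h | 20 h |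

- midnight (time / h: product / %, substrate / %): 6.00: 19.8, 81.3; 20.0: 17.3, 81.4; 25.0: 18.5, 82.0; 40.0: 19.2, 79.9; 72.0: 18.3, 80.8; 96.0: 19.2, 82.2; 120: 18.3, 81.5
- autumn (time / h: product / %, substrate / %): 2.00: 26.5, 74.0; 3.00: 26.4, 74.3; 4.00: 27.5, 72.1; 6.00: 26.0, 73.6; 10.0: 25.5, 73.9; 15.0: 24.7, 73.7; 25.0: 26.8, 73.0
- winter (time / h: product / %, substrate / %): 20.0: 10.0, 89.8; 40.0: 11.7, 87.5; 72.0: 11.4, 90.0; 96.0: 12.4, 90.5; 120: 9.3, 88.4

(readings scatter by 1 percentage point)

- the earlier runs were read with a standard deviation of 1 percentage point
- a reading or a percentage of product counts all its forms, free or not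

1. the flask that ends with the higher amount of product, in percent of the substrate charged, or "neither" when 2 percentage points or less lies between them (Monday's / Wednesday's / neither)
2. final product, as a percentage of the substrate charged, in Monday's
3. final product, as a percentage of the substrate charged, in Wednesday's

1. Fastest rung: the working life of the free enzyme. The autumn run is flat at its first reading, 2.00 h, and the midnight run at 6.00 h, so in our reading the work is over within those times.

2. Slowest rung: the plateau. The midnight run holds to 120 h with 81.5% substrate standing, so substrate isn't what stops it; we commit to free enzyme as the limiting reagent, spent after a set count.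

3. That count, the turnovers per free enzyme (total turnover number), is the product fraction over the enzyme fraction: mean plateaus of 18.7% and 26.2% read as 2780 at 10 °C and 1750 at 32 °C. The winter run, at double the substrate, reads 1100, which is less than 2780, so we stay with the runs at 0.10 M.

4. In powers of ten these are 3.44 and 3.24. Drawn straight through temperature, that gives 3440 turnovers per free enzyme at 0 °C and 1470 at 40 °C.

5. Wednesday's spends 6.0 h at 40 °C, longer than the 2.00 h that sufficed at 32 °C, so we expect its enzyme spent before the cooling and 14.7% product. Monday's has 20 h, against the 6.00 h that sufficed at 10 °C, so we take its count as used up and expect 34.4%. Our call is Monday's, by 20 percentage points.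

The forecast differs from ours: 15% for Monday's, 16% for Wednesday's, neither ahead, reading the runs as “against catalyst death and for reversible equilibrium”.

The flasks give 39.7% for Monday's and 14.1% for Wednesday's, so Monday's ends higher.

    free enzyme → unfolded enzyme (k = 0.00702 h⁻¹, Ea = 275 kJ mol⁻¹)
    substrate + free enzyme → product + free enzyme, rate k2*[substrate]*[free enzyme]/(1 + ([substrate]/Km2) + ([substrate]/Ksi2)^2) (39.6 mM, 0.0801 M, k = 4.05 × 10⁵ L mol⁻¹ h⁻¹, Ea = 38.0 kJ mol⁻¹)
    crystals ⇌ product, rate k3*(cs3 - [product]) while solid is left; crystals form when [product] > cs3 (solubility = 35.0 mM, k = 4.66 h⁻¹)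
    substrate + free enzyme → spent catalyst (k = 60.9 L mol⁻¹ h⁻¹, Ea = 54.0 kJ mol⁻¹)
    (constants at 40 °C)

Counted back, Monday's gave 3970 turnovers per free enzyme charged against our 3440, with spent catalyst at 98.2% of the catalyst charged after 20.0 h. Wednesday's held 0% free enzyme at 6.00 h, its change of temperature. On the neighbour of Monday's charged with 0.006 mol% free enzyme, the same 3440 gives 20.6% product, and that flask ended at 21.6%, with 78% of its substrate left.

The readings are calculated with made-up constants.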